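**Assumptions (one line each)**
- The target's single stereocentre (flavanone C2) is R by CIP analysis of the SMILES (O1 > aryl > C3 > H), i.e. the antipode of natural (2S)-abyssinone III.
- The facial sense of the new step cannot be predicted with confidence; the ligand enantiomer that furnishes 2R is the one used, as identified from the first run (chiral HPLC plus CD against the natural 2S series).
- 7-Hydroxychromone and 3-chloro-3-methylbut-1-yne are taken as catalogue chemicals.

**Retrosynthetic overview**
1. Target 11 ⇐ 7-O-TBS flavanone 10 by O-desilylation (last step).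
2. 10 ⇐ aryl bromide 6 + 7-silyloxychromone 9: the C2–aryl bond and the only stereocentre (2R) come from a new Ni-catalysed enantioselective reductive conjugate arylation.
3. 6 ⇐ aryl 1,1-dimethylpropargyl ether 5 (propargyl Claisen / oxa-6π gives the chromene ring) ⇐ 4-bromo-2-prenylphenol 3 ⇐ 4-bromophenol 1 (ortho C-prenylation).
4. Ring order: the benzopyranone A/C rings are bought intact (7-hydroxychromone 7); the B-unit chromene ring is formed in step 3; no ring is formed after fragment union.

**Route**

Step 1
Reactants: 1, 4-bromophenol; 2, prenyl bromide (1-bromo-3-methylbut-2-ene)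
Product: 3, 4-bromo-2-(3-methylbut-2-en-1-yl)phenol
Conditions: NaH (1.0 equiv), toluene, 0 °C; then 2, rt; separate O-prenyl ether by aqueous NaOH extraction
Reagents that add atoms: prenyl bromide, CC(C)=CCBr
Why: Ortho-selective C-alkylation of a tight sodium phenoxide ion pair in a non-polar solvent (phenoxide C-allylation); the para position is blocked by Br, and no stereocentre is formed.

Step 2
Reactants: 3, 4-bromo-2-(3-methylbut-2-en-1-yl)phenol; 4, 3-chloro-3-methylbut-1-yne
Product: 5, 4-bromo-1-[(2-methylbut-3-yn-2-yl)oxy]-2-(3-methylbut-2-en-1-yl)benzene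
Conditions: DBU, CuCl2·2H2O (1 mol %), MeCN, 0 °C → rt
Reagents that add atoms: 3-chloro-3-methylbut-1-yne, CC(C)(Cl)C#C
Why: Copper-catalysed propargylic O-alkylation of a phenol with a tertiary propargylic chloride (via a Cu-acetylide/allenylidene ion pair) gives the aryl 1,1-dimethylpropargyl ether cleanly; the aryl bromide and prenyl group are inert.

Step 3
Reactants: 5, 4-bromo-1-[(2-methylbut-3-yn-2-yl)oxy]-2-(3-methylbut-2-en-1-yl)benzene
Product: 6, 6-bromo-2,2-dimethyl-8-(3-methylbut-2-en-1-yl)-2H-chromene
Conditions: PhNEt2, 180 °C
Reagents that add atoms: none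
Why: Aromatic propargyl Claisen rearrangement to the only free ortho position, then 1,5-H shift and oxa-6π electrocyclisation, forms the 2,2-dimethyl-2H-chromene ring (an isomerisation, all atoms retained).

Step 4
Reactants: 7, 7-hydroxy-4H-chromen-4-one (7-hydroxychromone); 8, tert-butyldimethylsilyl chloride
Product: 9, 7-[(tert-butyldimethylsilyl)oxy]-4H-chromen-4-one
Conditions: TBSCl, imidazole, DMF, rt
Reagents that add atoms: TBSCl, CC(C)(C)[Si](C)(C)Cl
Why: Standard phenol silylation; it masks the acidic 7-OH, which would otherwise quench low-valent Ni and deactivate the enone as a phenoxide.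

Step 5 (key step, new)
Reactants: 6, 6-bromo-2,2-dimethyl-8-(3-methylbut-2-en-1-yl)-2H-chromene; 9, 7-[(tert-butyldimethylsilyl)oxy]-4H-chromen-4-one
Product: 10, (2R)-7-[(tert-butyldimethylsilyl)oxy]-2-[2,2-dimethyl-8-(3-methylbut-2-en-1-yl)-2H-chromen-6-yl]-2,3-dihydro-4H-chromen-4-one
Conditions: NiBr2·glyme (10 mol %), iPr-PyBox (12 mol %, as whichever enantiomer delivers the 2R product), Mn powder (3 equiv), TMSCl (3 equiv), DMA, 0 °C → rt; then 1 M HCl, THF, 0 °C, 15 min (hydrolyses the non-isolated 4-trimethylsilyloxy-2H-chromene); check ee by chiral HPLC and recrystallise 10 if needed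
Reagents that add atoms: none (both fragments are the listed reactants; TMSCl is incorporated only transiently as the silyl enol ether, and C3–H comes from the aqueous acid)
Why: Proposed new method: TMSCl reversibly O-silylates chromone 9 to a 4-silyloxybenzopyrylium ion, to which PyBox–Ni(0) adds at C2 to give a chiral 1-silyloxyallyl-nickel species; after Mn reduction this takes up ArBr 6 by oxidative addition, and C(sp2)–C(sp3) reductive elimination forms the C2–aryl bond on the Ni-bound face, the C2-symmetric tridentate ligand discriminating the enantiotopic faces of the planar cation to set C2 as R; the product leaves as a silyl enol ether that cannot ring-open by β-aryloxide elimination or epimerise before mild acid hydrolysis, and because no Ni–H is generated the prenyl and chromene alkenes are spectators; the closest known reaction types are the racemic Ni/terpyridine reductive conjugate addition of aryl halides to enones with chlorosilane and Mn, Ni/chiral N-ligand enantioselective reductive conjugate arylation of simple enones, and Ni-catalysed enantioselective arylation of pyridinium and chromene-acetal-derived cations, none of which has been shown on chromones.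

Step 6
Reactants: 10, (2R)-7-[(tert-butyldimethylsilyl)oxy]-2-[2,2-dimethyl-8-(3-methylbut-2-en-1-yl)-2H-chromen-6-yl]-2,3-dihydro-4H-chromen-4-one
Product: 11, ent-abyssinone III, (2R)-7-hydroxy-2-[2,2-dimethyl-8-(3-methylbut-2-en-1-yl)-2H-chromen-6-yl]-2,3-dihydro-4H-chromen-4-one
Conditions: TBAF/AcOH (1:1, 1.2 equiv), THF, 0 °C
Reagents that add atoms: none
Why: Fluoride-mediated cleavage of the aryl silyl ether; the AcOH buffer prevents build-up of phenoxide or C3 enolate, so no retro-oxa-Michael ring opening occurs and C2 stays R.

**Compound list**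
1 | 4-bromophenol | Oc1ccc(Br)cc1 | starting material
2 | prenyl bromide | CC(C)=CCBr | starting material
3 | 4-bromo-2-(3-methylbut-2-en-1-yl)phenol | CC(C)=CCc1cc(Br)ccc1O | intermediate
4 | 3-chloro-3-methylbut-1-yne | CC(C)(Cl)C#C | starting material
5 | 4-bromo-1-[(2-methylbut-3-yn-2-yl)oxy]-2-(3-methylbut-2-en-1-yl)benzene | CC(C)=CCc1cc(Br)ccc1OC(C)(C)C#C | intermediate
6 | 6-bromo-2,2-dimethyl-8-(3-methylbut-2-en-1-yl)-2H-chromene | CC(C)=CCc1cc(Br)cc2c1OC(C)(C)C=C2 | intermediate
7 | 7-hydroxy-4H-chromen-4-one | O=c1ccoc2cc(O)ccc12 | starting material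
8 | tert-butyldimethylsilyl chloride | CC(C)(C)[Si](C)(C)Cl | starting material
9 | 7-[(tert-butyldimethylsilyl)oxy]-4H-chromen-4-one | CC(C)(C)[Si](C)(C)Oc1ccc2c(c1)occc2=O | intermediate
10 | (2R)-7-[(tert-butyldimethylsilyl)oxy]-2-[2,2-dimethyl-8-(3-methylbut-2-en-1-yl)-2H-chromen-6-yl]chroman-4-one | CC(C)=CCc1cc([C@H]2CC(=O)c3ccc(O[Si](C)(C)C(C)(C)C)cc3O2)cc2c1OC(C)(C)C=C2 | intermediate
11 | ent-abyssinone III, (2R)-7-hydroxy-2-[2,2-dimethyl-8-(3-methylbut-2-en-1-yl)-2H-chromen-6-yl]chroman-4-one | CC(C)=CCc1cc([C@H]2CC(=O)c3ccc(O)cc3O2)cc2c1OC(C)(C)C=C2 | target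

**Totals**
- Total steps: 6
- Longest linear sequence: 5 (steps 1, 2, 3, 5, 6 from 4-bromophenol)

**Three steps most likely to fail, with fallbacks**
1. Step 5 (proposed new Ni reductive arylation). Risks are low ee, biaryl or ArH formation, Mn-mediated reductive dimerisation of the benzopyrylium, and sluggish reaction of the vinylogous ester. Fallback (known chemistry, different bond-forming logic): convert 6 to the arylboronic acid (n-BuLi, THF, −78 °C; B(OiPr)3; aqueous acid), then run the established Pd(OCOCF3)2/t-BuPyOx-catalysed asymmetric conjugate addition of arylboronic acids to chromones (NH4PF6, H2O, ClCH2CH2Cl, 60 °C) on 9. The ligand antipode is chosen to give 2R; a Rh(I)/chiral diene system is the alternative. This delivers the same intermediate 10.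
2. Step 1 (ortho C-prenylation). Risks are competing O-alkylation and bis-alkylation, giving a modest yield. Fallback: install the prenyl group by aromatic Claisen rearrangement instead. O-alkylate 1 with 4 (Cu/DBU as in step 2), semi-hydrogenate the alkyne (Lindlar) to the 1,1-dimethylallyl ether, and heat (about 120 °C) for the [3,3] shift to 3.
3. Step 6 (desilylation). Risk is fluoride-generated phenoxide or enolate triggering retro-oxa-Michael opening to the chalcone and erosion of ee. Fallback: change the protecting-group strategy. Carry the A ring as the 7-O-MOM ether (MOMCl, iPr2NEt on 7) and unmask with HCl/MeOH at rt–40 °C, acidic conditions under which flavanone C2 is configurationally stable and which the prenyl and dimethylchromene groups (no free ortho phenol in the B ring) tolerate.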